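G was the point, so I began with how much of it each flask could hold.

| setting | south-east | north-west | eta | alpha | beta | epsilon |
|---|---|---|---|---|---|---|
| D | 0.41 M | 0.61 M | 0.81 M | 0.81 M | 0.81 M | 0.81 M |
| temperature | 65 °C | 98 °C | 110 °C | 50 °C |  | 80 °C |
| remark | run made earlier | run made earlier |  |  | at 110 °C until 20 min, from then on at 50 °C |  |
| time |  |  | 30 min | 30 min | 30 min | 30 min |

| run | time / min | G / % | D / % |
|---|---|---|---|
| south-east | 30.0 | 64.9 | 36.0 |
| south-east | 40.0 | 65.4 | 34.2 |
| south-east | 60.0 | 65.9 | 33.9 |
| south-east | 90.0 | 65.7 | 34.4 |
| south-east | 150 | 66.3 | 33.7 |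
| south-east | 240 | 65.3 | 33.7 |
| south-east | 360 | 66.9 | 34.1 |
| north-west | 5.00 | 37.5 | 63.0 |
| north-west | 8.00 | 36.1 | 63.3 |
| north-west | 10.0 | 36.5 | 63.2 |
| north-west | 20.0 | 37.5 | 62.6 |
| north-west | 25.0 | 36.3 | 63.0 |
| north-west | 50.0 | 37.4 | 62.8 |
| north-west | 80.0 | 37.6 | 63.0 |

(readings scatter by 0.5 percentage points)

- the numbers in the tables scatter by 0.5 percentage points (one standard deviation)

1. the best flask by amount of G, in percent of the D charged; "all alike" if 1.5 percentage points covers them all (eta / alpha / beta / epsilon / all alike)
2. amount of G at the end, in percent of the D charged, eta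
3. amount of G at the end, in percent of the D charged, alpha
4. amount of G at the end, in percent of the D charged, beta
5. amount of G at the end, in percent of the D charged, epsilon

Both tables go flat, and G and D add up to about the charge, so I read each plateau as an equilibrium in which one D gives one G. The ratio K = cG/cD read 1.94 at 65 °C and 0.596 at 98 °C. The fall of ln K from the south-east temperature to the north-west temperature, 1.18, I called the slope. Drawn as a straight line in temperature, with the resting share of G as K divided by one plus K, it gave 27.9% at 110 °C, 53.2% at 80 °C and 76.9% at 50 °C.

Then came the clock. At 30.0 min the south-east flask stood 1.6 percentage points short of its plateau, as a mean over G and D. That put its relaxation constant near 0.125 min⁻¹, a half-life of 5.55 min. This is shorter than the 30 min of the flasks, and eta and epsilon are hotter than the south-east flask, so I expected those two to sit at their shares, which is thermodynamic control.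

My first pass put alpha at its share too. I put that back in and went round again, with alpha colder than the south-east flask. The north-west readings were on their plateau by 5.00 min, so I put that flask's constant at 0.637 min⁻¹ or more. That speed-up, carried down to 50 °C, gave alpha an upper estimate of 0.0596 min⁻¹ and an estimated ceiling of 64.0% of G, less than its share. I committed alpha to that ceiling.

The forecast gave eta 28.6%, alpha 49% (range 38% to 61%), beta 42.5% and epsilon 52.3%, with epsilon best: “Epsilon probably leads, narrowly over alpha.” Its eta and epsilon differ a little from my shares.

The flasks gave eta 28.5%, alpha 40.2%, beta 39.3% and epsilon 52.4%, with epsilon best.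

    D ⇌ G (K = 1.10, k = 0.00490 s⁻¹, Ea = 87.0 kJ mol⁻¹, ΔH = −38.0 kJ mol⁻¹)
    (constants at 80 °C)

D ⇌ G ran both ways in eta with a relaxation half-life of 0.0661 min, short against 30 min, and eta and epsilon already held 28.5% and 52.4% at 15.0 min, near the slope's 27.9% and 53.2%. Alpha was still climbing, under kinetic control, from 23.7% at 15.0 min to 40.2% at 30.0 min, 8.8 points below the forecast, and it stood at 78.5% after 300 min, near the slope's 76.9%. Beta held 28.5% until 20.0 min, then rose to 39.3%.

For eta repeated at 85 °C, the slope gives a share of 48.7%. The computed flask holds 47.9%.

(The data are simulated from invented constants; scatter was added.)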